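## Retrosynthetic overview

1. The target is released from its bis-carbamate by one reductive cleavage of both N,N-diisopropylcarbamates.
2. Key disconnection C5'–C6' (the diol bond): C1 of geraniol, turned into a configurationally defined α-lithiated O-carbamate (an α-oxy carbanion), adds to the aldehyde carbon of a chromene enal. Both carbinol centres are set in this step.
3. The chromene enal comes from a (2R,3S)-3-phenylthiochroman by sulfoxide syn-elimination. The chroman comes from an ortho-alkenyl phenol by catalytic enantioselective sulfenoetherification, which sets C2.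
4. That phenol comes from an ortho-geranyl phenol and methacrolein by cross-metathesis. The ortho-geranyl phenol comes from mono-protected 2-methylhydroquinone and geranyl bromide.
5. Rings: the benzene ring is bought. The pyran ring is closed in step 4 (as a chroman) and dehydrogenated to the 2H-chromene in step 5. No other ring is formed.

Assumption: side-chain carbons are numbered C1' to C13' outward from C2 of the chromene; the (R)-selenophosphoramide and (−)-sparteine are taken, by analogy with simpler substrates, to give the enantiomeric series drawn, and the antipodal catalyst or (+)-sparteine would be used if either sense proved opposite.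

## Route

Step 1
Reactants: 1 2-methylhydroquinone (2-methylbenzene-1,4-diol)
Product: 2 4-hydroxy-3-methylphenyl N,N-diisopropylcarbamate
Conditions: NaH (1.0 equiv), THF, 0 °C; i-Pr2NCOCl (1.0 equiv), 0 to 65 °C
Reagents that add atoms: N,N-diisopropylcarbamoyl chloride, CC(C)N(C(C)C)C(Cl)=O
Why: O-Carbamoylation (nucleophilic acyl substitution) of the mono-phenoxide goes to the unhindered 4-OH because the 1-OH is flanked by the ortho-methyl group and the carbamoyl chloride is bulky, which leaves free exactly the hydroxyl that later becomes the ring oxygen; no stereocentre is formed.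

Step 2
Reactants: 2 4-hydroxy-3-methylphenyl N,N-diisopropylcarbamate; 3 geranyl bromide
Product: 4 3-[(2E)-3,7-dimethylocta-2,6-dien-1-yl]-4-hydroxy-5-methylphenyl N,N-diisopropylcarbamate
Conditions: NaH (1.05 equiv), toluene, 0 °C; 3 (1.0 equiv), rt, 16 h
Reagents that add atoms: none
Why: Ortho-C-alkylation of a sodium phenoxide in a non-polar solvent (tight ion pair, SN2 at the primary allylic bromide with the E-alkene retained) can only go to the single free ortho carbon, since the other ortho carbon carries the methyl group and the para position the carbamate; no stereocentre is formed.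

Step 3
Reactants: 4 ortho-geranyl phenol carbamate; 5 methacrolein
Product: 6 3-[(2E,6E)-3,7-dimethyl-8-oxoocta-2,6-dien-1-yl]-4-hydroxy-5-methylphenyl N,N-diisopropylcarbamate
Conditions: 5 (5 equiv), second-generation Hoveyda–Grubbs catalyst RuCl2(H2IMes)(=CH-C6H4-2-O-i-Pr) (5 mol %), CH2Cl2, 40 °C, 12 h
Reagents that add atoms: none
Why: Olefin cross-metathesis exchanges the isopropylidene terminus for the methacrolein alkylidene with loss of isobutene and gives the E-enal under thermodynamic control, while the internal trisubstituted alkene is too hindered to react and the new electron-poor alkene is inert to the electrophile of step 4; no stereocentre is formed.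

Step 4
Reactants: 6 enal phenol carbamate
Product: 7 (2R,3S)-2,8-dimethyl-2-[(3E)-4-methyl-5-oxopent-3-en-1-yl]-3-(phenylsulfanyl)-3,4-dihydro-2H-chromen-6-yl N,N-diisopropylcarbamate
Conditions: N-(phenylthio)phthalimide (1.1 equiv), (R)-BINAM-derived selenophosphoramide (R)-C20H12(NMe)2P(=Se)N(i-Pr)2 (10 mol %), MsOH (0.5 equiv), CH2Cl2, −20 °C, 48 h
Reagents that add atoms: N-(phenylthio)phthalimide, O=C1c2ccccc2C(=O)N1Sc1ccccc1
Why: Lewis-base-catalysed enantioselective sulfenoetherification, in which the chiral selenophosphoramide delivers PhS+ to one face of the E-trisubstituted alkene and the phenol oxygen attacks the tertiary carbon from the opposite face (anti addition, 6-endo, Markovnikov), closes the pyran ring and sets C2 (R) and C3 (S) in one event.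

Step 5
Reactants: 7 (2R,3S)-3-phenylthiochroman enal
Product: 9 (2R)-2,8-dimethyl-2-[(3E)-4-methyl-5-oxopent-3-en-1-yl]-2H-chromen-6-yl N,N-diisopropylcarbamate, via sulfoxide 8 (not isolated)
Conditions: mCPBA (1.0 equiv), CH2Cl2, −78 °C; then solvent switch to toluene, 90 °C, 2 h, dark
Reagents that add atoms: none
Why: Chemoselective sulfide oxidation followed by thermal syn-elimination of the aryl sulfoxide, which can only take a benzylic hydrogen at C4 because C2 is quaternary, gives the C3=C4 double bond under conditions (90 °C, dark) that do not open the pyran ring, so C2 stays R.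

Step 6
Reactants: 10 geraniol
Product: 11 (2E)-3,7-dimethylocta-2,6-dien-1-yl N,N-diisopropylcarbamate (geranyl carbamate)
Conditions: NaH (1.2 equiv), THF, 0 °C; i-Pr2NCOCl (1.1 equiv), 65 °C, 12 h
Reagents that add atoms: N,N-diisopropylcarbamoyl chloride, CC(C)N(C(C)C)C(Cl)=O
Why: O-Carbamoylation of the sodium alkoxide (nucleophilic acyl substitution) installs the directing and acidifying group needed for the α-lithiation of step 7 without touching the E-alkene; no stereocentre is formed.

Step 7
Reactants: 11 geranyl N,N-diisopropylcarbamate; 9 (2R)-chromene enal carbamate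
Product: 13 (2R)-2-[(3E,5R,6R,7E)-6-(N,N-diisopropylcarbamoyloxy)-5-hydroxy-4,8,12-trimethyltrideca-3,7,11-trien-1-yl]-2,8-dimethyl-2H-chromen-6-yl N,N-diisopropylcarbamate, via lithiated carbamate 12 (not isolated)
Conditions: 11 (1.3 equiv), (−)-sparteine (1.35 equiv), n-BuLi (1.25 equiv), toluene, −78 °C, 1 h; 9 (1.0 equiv), −78 °C, 2 h; AcOH, −78 °C
Reagents that add atoms: none
Why: Proposed new method: n-BuLi/(−)-sparteine removes the pro-S proton of the allylic O-carbamate to give the carbamate-chelated, sparteine-ligated α-oxy allyllithium 12, which is expected to add to the aldehyde at its α-carbon (the γ-terminus is fully substituted) with retention through a lithium-bridged four-centre transition state, fixing C6' as R, while the aldehyde oxygen sits next to the chelating carbamate oxygen and the alkenyl residue of 9 takes the sector beside the small hydrogen, fixing C5' as R (syn adduct, modest selectivity expected, minor anti isomer removed by chromatography); the closest known reactions are the sparteine-mediated asymmetric deprotonation and retentive electrophilic substitution of O-alkyl carbamates and the α-/γ-hydroxyalkylation (homoaldol chemistry) of lithiated 2-alkenyl carbamates.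

Step 8
Reactants: 13 bis-carbamate adduct
Product: 14 (2R)-2-[(3E,5R,6R,7E)-5,6-dihydroxy-4,8,12-trimethyltrideca-3,7,11-trien-1-yl]-2,8-dimethyl-2H-chromen-6-ol
Conditions: LiAlH4 (6 equiv), THF, 0 to 65 °C, 6 h; aqueous KNaC4H4O6 (potassium sodium tartrate) work-up
Reagents that add atoms: none
Why: Reductive carbamate cleavage by hydride attack at each carbamoyl carbon (the nitrogen part leaves as the N-methylamine) frees the phenol and the 6'-hydroxyl without breaking any bond to C2, C5' or C6', so all three stereocentres are retained, and any adduct in which the carbamoyl group has shifted to the neighbouring oxygen gives the same diol.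

## Compound list

1 | 2-methylhydroquinone (2-methylbenzene-1,4-diol) | Cc1cc(O)ccc1O | starting material
2 | 4-hydroxy-3-methylphenyl N,N-diisopropylcarbamate | CC(C)N(C(C)C)C(=O)Oc1ccc(O)c(C)c1 | intermediate
3 | geranyl bromide, (2E)-1-bromo-3,7-dimethylocta-2,6-diene | CC(C)=CCC/C(C)=C/CBr | starting material
4 | 3-[(2E)-3,7-dimethylocta-2,6-dien-1-yl]-4-hydroxy-5-methylphenyl N,N-diisopropylcarbamate | CC(C)=CCC/C(C)=C/Cc1cc(OC(=O)N(C(C)C)C(C)C)cc(C)c1O | intermediate
5 | methacrolein (2-methylprop-2-enal) | CC(=C)C=O | starting material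
6 | 3-[(2E,6E)-3,7-dimethyl-8-oxoocta-2,6-dien-1-yl]-4-hydroxy-5-methylphenyl N,N-diisopropylcarbamate | O=C/C(C)=C/CC/C(C)=C/Cc1cc(OC(=O)N(C(C)C)C(C)C)cc(C)c1O | intermediate
7 | (2R,3S)-2,8-dimethyl-2-[(3E)-4-methyl-5-oxopent-3-en-1-yl]-3-(phenylsulfanyl)-3,4-dihydro-2H-chromen-6-yl N,N-diisopropylcarbamate | O=C/C(C)=C/CC[C@]1(C)[C@@H](Sc3ccccc3)Cc2cc(OC(=O)N(C(C)C)C(C)C)cc(C)c2O1 | intermediate
8 | (2R,3S)-2,8-dimethyl-2-[(3E)-4-methyl-5-oxopent-3-en-1-yl]-3-(phenylsulfinyl)-3,4-dihydro-2H-chromen-6-yl N,N-diisopropylcarbamate (both configurations at sulfur) | O=C/C(C)=C/CC[C@]1(C)[C@@H](S(=O)c3ccccc3)Cc2cc(OC(=O)N(C(C)C)C(C)C)cc(C)c2O1 | intermediate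
9 | (2R)-2,8-dimethyl-2-[(3E)-4-methyl-5-oxopent-3-en-1-yl]-2H-chromen-6-yl N,N-diisopropylcarbamate | O=C/C(C)=C/CC[C@]1(C)C=Cc2cc(OC(=O)N(C(C)C)C(C)C)cc(C)c2O1 | intermediate
10 | geraniol, (2E)-3,7-dimethylocta-2,6-dien-1-ol | CC(C)=CCC/C(C)=C/CO | starting material
11 | (2E)-3,7-dimethylocta-2,6-dien-1-yl N,N-diisopropylcarbamate | CC(C)=CCC/C(C)=C/COC(=O)N(C(C)C)C(C)C | intermediate
12 | (1S,2E)-1-lithio-3,7-dimethylocta-2,6-dien-1-yl N,N-diisopropylcarbamate, as its (−)-sparteine complex | [Li][C@H](OC(=O)N(C(C)C)C(C)C)/C=C(\C)CCC=C(C)C | intermediate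
13 | (2R)-2-[(3E,5R,6R,7E)-6-(N,N-diisopropylcarbamoyloxy)-5-hydroxy-4,8,12-trimethyltrideca-3,7,11-trien-1-yl]-2,8-dimethyl-2H-chromen-6-yl N,N-diisopropylcarbamate | CC(C)=CCC/C(C)=C/[C@@H](OC(=O)N(C(C)C)C(C)C)[C@H](O)/C(C)=C/CC[C@]1(C)C=Cc2cc(OC(=O)N(C(C)C)C(C)C)cc(C)c2O1 | intermediate
14 | (2R)-2-[(3E,5R,6R,7E)-5,6-dihydroxy-4,8,12-trimethyltrideca-3,7,11-trien-1-yl]-2,8-dimethyl-2H-chromen-6-ol | CC(C)=CCC/C(C)=C/[C@@H](O)[C@H](O)/C(C)=C/CC[C@]1(C)C=Cc2cc(O)cc(C)c2O1 | target

## Step count and risk

Total steps: 8. Longest linear sequence: 7 steps (1 → 2 → 4 → 6 → 7 → 9 → 13 → 14); step 6 prepares the second fragment.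

The three steps most likely to fail:

Step 7 (key coupling). The α- versus γ-regiochemistry of 12, its configurational stability and the syn:anti ratio are all untested on this substrate. Fallback: setting out from 9, the aldehyde is oxidised (NaClO2, NaH2PO4, 2-methyl-2-butene, t-BuOH/H2O) to (2E)-5-[(2R)-6-(N,N-diisopropylcarbamoyloxy)-2,8-dimethyl-2H-chromen-2-yl]-2-methylpent-2-enoic acid F1. F1 is coupled with MeNHOMe·HCl (EDC·HCl, DMAP, CH2Cl2) to the Weinreb amide F2. Then 12 (made from 11 as in step 7) is acylated by F2 at −78 °C and quenched cold with AcOH to give the (6'R)-6'-carbamoyloxy-5'-ketone F3. Felkin–Anh-controlled 1,2-reduction with LiBH(s-Bu)3 (THF, −78 °C) sets C5' and returns to 13. The second carbinol centre then depends on a substrate-controlled ketone reduction and no longer on the topicity of an aldehyde addition.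

Step 4 (enantioselective ring closure). Enantioselectivity and 6-endo selectivity are unproven for this hindered, electron-poor phenol. Fallback: setting out from 6, a non-asymmetric 6-endo oxypalladation/β-hydride elimination (Pd(dba)2, bis(dibenzylideneacetone)palladium, KHCO3, DMSO/H2O, air, 60 °C) gives the racemic chromene enal F4 in one step. Preparative chromatography on a chiral stationary phase (amylose tris(3,5-dimethylphenylcarbamate), hexane/i-PrOH) then gives 9, so steps 4 and 5 are both bypassed. The unwanted enantiomer can be racemised by irradiation (reversible electrocyclic ring opening) and recycled.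

Step 2 (C- versus O-alkylation). O-Alkylation and dialkylation can compete with ortho-C-alkylation. Fallback: setting out from 2, O-alkylation with 3 (K2CO3, acetone, 56 °C) gives the aryl geranyl ether F5. Montmorillonite K10 clay (CH2Cl2, 0 °C) then moves the geranyl group to the free ortho carbon by a formal [1,3]-shift and returns to 4.

## Further compounds

F1 | step 7 | (2E)-5-[(2R)-6-(N,N-diisopropylcarbamoyloxy)-2,8-dimethyl-2H-chromen-2-yl]-2-methylpent-2-enoic acid | OC(=O)/C(C)=C/CC[C@]1(C)C=Cc2cc(OC(=O)N(C(C)C)C(C)C)cc(C)c2O1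
F2 | step 7 | (2R)-2-[(3E)-5-[methoxy(methyl)amino]-4-methyl-5-oxopent-3-en-1-yl]-2,8-dimethyl-2H-chromen-6-yl N,N-diisopropylcarbamate | CON(C)C(=O)/C(C)=C/CC[C@]1(C)C=Cc2cc(OC(=O)N(C(C)C)C(C)C)cc(C)c2O1
F3 | step 7 | (2R)-2-[(3E,6R,7E)-6-(N,N-diisopropylcarbamoyloxy)-4,8,12-trimethyl-5-oxotrideca-3,7,11-trien-1-yl]-2,8-dimethyl-2H-chromen-6-yl N,N-diisopropylcarbamate | CC(C)=CCC/C(C)=C/[C@@H](OC(=O)N(C(C)C)C(C)C)C(=O)/C(C)=C/CC[C@]1(C)C=Cc2cc(OC(=O)N(C(C)C)C(C)C)cc(C)c2O1
F4 | step 4 | racemic 2,8-dimethyl-2-[(3E)-4-methyl-5-oxopent-3-en-1-yl]-2H-chromen-6-yl N,N-diisopropylcarbamate | O=C/C(C)=C/CCC1(C)C=Cc2cc(OC(=O)N(C(C)C)C(C)C)cc(C)c2O1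
F5 | step 2 | 4-[(2E)-3,7-dimethylocta-2,6-dien-1-yloxy]-3-methylphenyl N,N-diisopropylcarbamate | CC(C)=CCC/C(C)=C/COc1ccc(OC(=O)N(C(C)C)C(C)C)cc1C
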